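## Retrosynthetic overview

- The target is 1-(3,4-dihydroxy-5-methoxyphenyl)-7-(3,4-dihydroxyphenyl)heptan-3-one. No ring is formed in the route: rings A and B are bought with their oxygen patterns (from 1 and 6), and there is no stereocentre.
- Enabling feature: ring A carbon C1' (flanked by C2'–H and C6'–H, para to O-4') is linked to the C3 ketone by the two-carbon bridge C1–C2. Raised to the alkyne level, C1'–C1≡C2–C3(=O) is an aryl alkynyl ketone, which is the retron of an aryl iodide + C2 acetylene unit + acyl chloride three-component coupling.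
- Key disconnections: C1'(ring A)–C1 and C2–C3, both made in one pot (step 7); C6=C7 by vinylogous Horner–Wadsworth–Emmons olefination of the ring B aldehyde.
- Ring A iodide from o-vanillin: iodination para to the phenol, Dakin oxidation (CHO to OH), benzylation.
- One final hydrogenation removes the alkyne, both alkenes and all four benzyl ethers; the C3 ketone is aliphatic and the ring A methyl ether is inert.

Key step: step 7

Remark: chain atoms are numbered C1–C7 from ring A (C3 = ketone) and ring A atoms C1'–C6' (C1' bears the chain); the 2E,4E geometry of 8–13 only serves to define the intermediates and is erased in step 8.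

## Route

Step 1
Reactants: 1 o-vanillin (2-hydroxy-3-methoxybenzaldehyde)
Product: 2 2-hydroxy-5-iodo-3-methoxybenzaldehyde
Conditions: NIS (1.05 equiv), TFA (cat.), MeCN, 0 °C to rt
Reagents that add atoms: N-iodosuccinimide, O=C1CCC(=O)N1I
Why: Electrophilic aromatic iodination, in which the free phenol directs para (both its ortho positions are substituted) and the formyl group directs meta, so both point to C5.

Step 2
Reactants: 2 2-hydroxy-5-iodo-3-methoxybenzaldehyde
Product: 4 5-iodo-3-methoxybenzene-1,2-diol, via aryl formate 3 (not isolated)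
Conditions: NaOH (1.0 equiv), 30% H2O2 (1.1 equiv), H2O/THF, 0 °C to rt, under N2
Reagents that add atoms: hydrogen peroxide, OO
Why: Dakin oxidation, in which the hydroperoxide anion adds to the aldehyde, the electron-rich aryl group migrates to oxygen and the formate 3 is hydrolysed in the basic medium, the classical conversion of ortho-hydroxybenzaldehydes into catechols.

Step 3
Reactants: 4 5-iodo-3-methoxybenzene-1,2-diol
Product: 5 1,2-bis(benzyloxy)-5-iodo-3-methoxybenzene
Conditions: BnBr (2.3 equiv), K2CO3 (3 equiv), DMF, rt to 50 °C, under N2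
Reagents that add atoms: benzyl bromide, BrCc1ccccc1
Why: Williamson ether synthesis on both phenoxides, with benzyl chosen because the hydrogenolysis in step 8 removes it while the ring A methyl ether stays.

Step 4
Reactants: 6 3,4-bis(benzyloxy)benzaldehyde; 7 triethyl 4-phosphonocrotonate (ethyl (2E)-4-(diethoxyphosphoryl)but-2-enoate)
Product: 8 ethyl (2E,4E)-5-[3,4-bis(benzyloxy)phenyl]penta-2,4-dienoate
Conditions: LiN(SiMe3)2 (1.1 equiv), THF, −78 °C to rt
Reagents that add atoms: none
Why: Vinylogous Horner–Wadsworth–Emmons olefination, in which the stabilised anion of 7 adds through the carbon next to phosphorus and reversible addition/elimination should give the new C6=C7 bond as the E isomer with the 2E geometry of 7 retained.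

Step 5
Reactants: 8 ethyl (2E,4E)-5-[3,4-bis(benzyloxy)phenyl]penta-2,4-dienoate
Product: 9 (2E,4E)-5-[3,4-bis(benzyloxy)phenyl]penta-2,4-dienoic acid
Conditions: LiOH·H2O (3 equiv), THF/EtOH/H2O, 40 °C; then 1 M HCl
Reagents that add atoms: lithium hydroxide, [Li+].[OH-]
Why: Ester saponification by hydroxide (acyl–oxygen cleavage), which leaves the benzyl ethers and the conjugated diene untouched.

Step 6
Reactants: 9 (2E,4E)-5-[3,4-bis(benzyloxy)phenyl]penta-2,4-dienoic acid
Product: 10 (2E,4E)-5-[3,4-bis(benzyloxy)phenyl]penta-2,4-dienoyl chloride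
Conditions: (COCl)2 (1.5 equiv), DMF (cat.), CH2Cl2, 0 °C to rt; evaporation, used crude
Reagents that add atoms: oxalyl chloride, ClC(=O)C(=O)Cl
Why: Acyl chloride formation with oxalyl chloride under DMF catalysis (chloroiminium activation), the standard access to piperoyl-type dienoyl chlorides, to which benzyl ethers are stable.

Step 7
Reactants: 5 1,2-bis(benzyloxy)-5-iodo-3-methoxybenzene; 11 ethynylmagnesium bromide; 10 (2E,4E)-5-[3,4-bis(benzyloxy)phenyl]penta-2,4-dienoyl chloride
Product: 13 (4E,6E)-1-[3,4-bis(benzyloxy)-5-methoxyphenyl]-7-[3,4-bis(benzyloxy)phenyl]hepta-4,6-dien-1-yn-3-one, via arylacetylene 12 (not isolated)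
Conditions: 11 (1.3 equiv, 0.5 M in THF), PdCl2(PPh3)2 (3 mol%), THF, rt; then CuI (6 mol%), NEt3 (1.5 equiv), 10 (1.4 equiv), THF, rt
Reagents that add atoms: none
Why: Zerovalent palladium (formed from PdCl2(PPh3)2 and 11) inserts into the C–I bond at ring A carbon C1', transmetalation with the ethynyl Grignard and reductive elimination forge the C1'–C1 bond and give 12; after addition of CuI, NEt3 and 10 the same palladium inserts into the acyl C–Cl bond, the copper acetylide of 12 transmetalates and reductive elimination closes the C2–C3 bond. The closest known reaction type is the consecutive one-pot Kumada-type ethynylation of aryl iodides with ethynylmagnesium bromide followed by acyl Sonogashira coupling to alkynones. No ring is closed and no stereocentre is formed; the 4E,6E geometry of 10 is only carried through. The step needs mono-arylation of the two-carbon unit and acylation at the alkyne terminus instead of carbonyl addition: the first should be secured by the excess of 11 and by the unhindered, fast-reacting iodide 5 (C2'–H and C6'–H flank the reacting carbon), which is used up before 12 is activated by copper and amine, the second by the catalytic acyl-palladium pathway and by the absence of an sp3 α-hydrogen in 10, so that NEt3 cannot convert it into a ketene. Residual 11 is scavenged by the small excess of 10.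

Step 8
Reactants: 13 (4E,6E)-1-[3,4-bis(benzyloxy)-5-methoxyphenyl]-7-[3,4-bis(benzyloxy)phenyl]hepta-4,6-dien-1-yn-3-one
Product: 14 1-(3,4-dihydroxy-5-methoxyphenyl)-7-(3,4-dihydroxyphenyl)heptan-3-one
Conditions: H2 (1–3 bar), 10% Pd/C, EtOAc/EtOH, rt; filtration under argon
Reagents that add atoms: none
Why: Heterogeneous catalytic hydrogenation and O-benzyl hydrogenolysis in one operation, in which Pd/C should saturate the alkyne and both alkenes and cleave the four benzyl ethers while the C3 ketone (benzylic to neither ring) and the aryl methyl ether are inert at room temperature and low pressure.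

## Compound list

1 | o-vanillin (2-hydroxy-3-methoxybenzaldehyde) | COc1cccc(C=O)c1O | starting material
2 | 2-hydroxy-5-iodo-3-methoxybenzaldehyde | COc1cc(I)cc(C=O)c1O | intermediate
3 | 2-hydroxy-5-iodo-3-methoxyphenyl formate | COc1cc(I)cc(OC=O)c1O | intermediate
4 | 5-iodo-3-methoxybenzene-1,2-diol | COc1cc(I)cc(O)c1O | intermediate
5 | 1,2-bis(benzyloxy)-5-iodo-3-methoxybenzene | COc1cc(I)cc(OCc2ccccc2)c1OCc1ccccc1 | intermediate
6 | 3,4-bis(benzyloxy)benzaldehyde | O=Cc1ccc(OCc2ccccc2)c(OCc2ccccc2)c1 | starting material
7 | triethyl 4-phosphonocrotonate | CCOC(=O)/C=C/CP(=O)(OCC)OCC | starting material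
8 | ethyl (2E,4E)-5-[3,4-bis(benzyloxy)phenyl]penta-2,4-dienoate | CCOC(=O)/C=C/C=C/c1ccc(OCc2ccccc2)c(OCc2ccccc2)c1 | intermediate
9 | (2E,4E)-5-[3,4-bis(benzyloxy)phenyl]penta-2,4-dienoic acid | OC(=O)/C=C/C=C/c1ccc(OCc2ccccc2)c(OCc2ccccc2)c1 | intermediate
10 | (2E,4E)-5-[3,4-bis(benzyloxy)phenyl]penta-2,4-dienoyl chloride | ClC(=O)/C=C/C=C/c1ccc(OCc2ccccc2)c(OCc2ccccc2)c1 | intermediate
11 | ethynylmagnesium bromide | C#C[Mg]Br | starting material
12 | 1,2-bis(benzyloxy)-5-ethynyl-3-methoxybenzene | COc1cc(C#C)cc(OCc2ccccc2)c1OCc1ccccc1 | intermediate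
13 | (4E,6E)-1-[3,4-bis(benzyloxy)-5-methoxyphenyl]-7-[3,4-bis(benzyloxy)phenyl]hepta-4,6-dien-1-yn-3-one | COc1cc(C#CC(=O)/C=C/C=C/c2ccc(OCc3ccccc3)c(OCc3ccccc3)c2)cc(OCc2ccccc2)c1OCc1ccccc1 | intermediate
14 | 1-(3,4-dihydroxy-5-methoxyphenyl)-7-(3,4-dihydroxyphenyl)heptan-3-one | COc1cc(CCC(=O)CCCCc2ccc(O)c(O)c2)cc(O)c1O | target

## Step count and risks

Total steps: 8. Longest linear sequence: 5 steps (steps 1, 2, 3, 7, 8; the ring B branch, steps 4, 5, 6, 7, 8, is equally long).

Steps most likely to fail:

1. Step 7. Proton exchange between 12 and 11 may lead to a second arylation of the acetylene unit, 12 may dimerise oxidatively at the copper stage, and magnesium acetylides may add to the carbonyl group of 10 or 13. The fallback sets out from 5 and 10 and comes back at 13. Sonogashira coupling of 5 with ethynyltrimethylsilane (PdCl2(PPh3)2, CuI, NEt3, THF) should give {[3,4-bis(benzyloxy)-5-methoxyphenyl]ethynyl}trimethylsilane F1, and K2CO3 in MeOH should release 12, now isolated. Separately, 10 with MeNHOMe·HCl and NEt3 in CH2Cl2 should give the Weinreb amide (2E,4E)-5-[3,4-bis(benzyloxy)phenyl]-N-methoxy-N-methylpenta-2,4-dienamide F2. Deprotonation of 12 with n-BuLi (THF, −78 °C) and addition to F2 should give 13 after acidic work-up, the chelated adduct preventing over-addition.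

2. Step 8. The C3 ketone may be over-reduced on the long exposure needed for four hydrogenolyses, traces of iodide, copper or phosphine from step 7 may poison the catalyst and leave benzyl ethers, and the free catechols may oxidise in air on work-up. The fallback sets out from 13 and comes back at 14. Hydrogenation over Pd/C poisoned with Ph2S (H2, EtOAc, rt) should saturate only the C–C multiple bonds and give 1-[3,4-bis(benzyloxy)-5-methoxyphenyl]-7-[3,4-bis(benzyloxy)phenyl]heptan-3-one F3. Lewis-acid debenzylation with BCl3 and pentamethylbenzene as cation scavenger (CH2Cl2, −78 °C) should then cleave the four benzyl ethers without touching the methyl ether or the ketone and give 14.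

3. Step 2. Alkaline peroxide or air may oxidise the electron-rich catechol further, to the ortho-quinone and ring-cleavage products. The fallback sets out from 2 and comes back at 5, and never exposes a free catechol. Benzylation of 2 (BnBr, K2CO3, DMF) should give 2-(benzyloxy)-5-iodo-3-methoxybenzaldehyde F4. Baeyer–Villiger oxidation (mCPBA, KHCO3, CH2Cl2) should give 2-(benzyloxy)-5-iodo-3-methoxyphenyl formate F5, and methanolysis (K2CO3, MeOH) should give 2-(benzyloxy)-5-iodo-3-methoxyphenol F6. A second benzylation (BnBr, K2CO3, DMF) should give 5.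

Further compounds
F1 | step 7 | {[3,4-bis(benzyloxy)-5-methoxyphenyl]ethynyl}trimethylsilane | COc1cc(C#C[Si](C)(C)C)cc(OCc2ccccc2)c1OCc1ccccc1
F2 | step 7 | (2E,4E)-5-[3,4-bis(benzyloxy)phenyl]-N-methoxy-N-methylpenta-2,4-dienamide | CON(C)C(=O)/C=C/C=C/c1ccc(OCc2ccccc2)c(OCc2ccccc2)c1
F3 | step 8 | 1-[3,4-bis(benzyloxy)-5-methoxyphenyl]-7-[3,4-bis(benzyloxy)phenyl]heptan-3-one | COc1cc(CCC(=O)CCCCc2ccc(OCc3ccccc3)c(OCc3ccccc3)c2)cc(OCc2ccccc2)c1OCc1ccccc1
F4 | step 2 | 2-(benzyloxy)-5-iodo-3-methoxybenzaldehyde | COc1cc(I)cc(C=O)c1OCc1ccccc1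
F5 | step 2 | 2-(benzyloxy)-5-iodo-3-methoxyphenyl formate | COc1cc(I)cc(OC=O)c1OCc1ccccc1
F6 | step 2 | 2-(benzyloxy)-5-iodo-3-methoxyphenol | COc1cc(I)cc(O)c1OCc1ccccc1
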